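Start with the easy step: G dissolves to D, and D stops at its solubility of 0.97 M while solid remains.

    D ⇌ Z (K1 = 0.013, k1 = 0.080 s⁻¹)
    E + Z → E.Z (k2 = 0.079 M⁻¹ s⁻¹)
    D ⇌ X (K3 = 0.46, k3 = 0.052 s⁻¹)
    G ⇌ D, rate k4*(cs4 - [D]) while solid is left; crystals form when [D] > cs4 (cs4 = 0.97 M, k4 = 1.3 s⁻¹)
    2 E → E2 (k5 = 0.033 M⁻¹ s⁻¹)

G 1.5 M; E 2.25 M; time 8.0 min

- part of the G that has turned into other species by 8.0 min (what has only dissolved does not count)
- amount of E.Z at 8.0 min, in percent of the G charged
- amount of E.Z if the flask were left three thousand times as long, in percent of the G charged

- for a step with 2 of a species take k times the square, and two of it per event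
- given per volume of solution although it is solid: G
- at the start none of G is in solution
- what has only dissolved of G counts as not reacted
- what has gone from D into another species counts as reacted, even if it can come back
- run time (flask): 8.0 min

**Solution room.** D and X relax with a half-life of 0.0700 min, D and Z with one of 0.111 s, both far shorter than the run, so take X and Z at 0.46 and 0.013 times D. A saturated solution then holds 95.3% of the G charge as D, Z and X together: call this share the room. Work with what is left: while solid remains, the solid fraction is one minus the room minus the E.Z fraction.

**Two extremes.** If E made no E.Z, 4.75% of the charge would stay solid, and conversion would be the X and Z share, 30.6%. If E made no E2, its 1.50 equivalents would cover the whole charge.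

**My reckoning.** With Z held at 0.841% of the charge, E at its charge would go to E2 149 times faster than to E.Z, so the flask lies near the first extreme. Following the E left, I get 4.08% as E.Z by 8.0 min and conversion 34.7%. With Z held to the end, I get 5.04% as E.Z in the end, but that is more than the 4.75% outside the room, so the solid goes first and my last figure stands high.

**The forecast.** It gives conversion 34.5%, E.Z 3.9% at 8.0 min and E.Z 4.9% after the long wait, on the ground that “the dimerisation of E uses up nearly all the reagent within tens of seconds”.

**The flask.** The simulation gives conversion 34.5%, E.Z 3.91% at 8.0 min and E.Z 4.87% after the long wait, close to the forecast, and my E.Z at 8.0 min stands higher than the simulated one by 0.17 percentage points.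

**At rest?** With 3.91% as E.Z, the room leaves 0.841% solid; this flask shows G at 0.843% at 8.00 min. In the neighbour flask charged with 2.5 M of G, the room is 57.2%, and E.Z at 2.34% leaves 40.5% solid; that flask shows G at 40.5% at 8.00 min. The first flask has not quite come to rest: E stands at 1.08% of its charge at 8.00 min, and the largest change of a share over the second half of the time is 0.57 points. By 80.0 min, that flask gains 0.95 points of E.Z, reaching 4.86%, more than the 4.75% outside the room, and its G falls to 0%.

(The rate constants are invented; the result is computed.)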